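**Plan**

1. The target is ring A (a resorcinol monomethyl ether carrying two 4-hydroxybenzyl groups) joined by a CH2CH2 bridge to ring B. Ring B is numbered C1' (bridge), C2' (H), C3' (OH), C4' (4-hydroxybenzyl), C5', C6'. The enabling feature is that ring B is a phenol with the benzyl group on C4' ortho to the C3' hydroxyl and the bridge on C1' meta to it, i.e. the aromatised form of a 3-alkyl-6-benzylcyclohex-2-en-1-one (C3' = carbonyl carbon, C4' = α'-carbon, C1' = β-carbon).
2. Retrosynthesis: remove the four O-benzyl groups, return ring B to the cyclohexenone level, place an ester on C6', then cut C5'–C6' (conjugate addition) and C1'–C2' (aldol condensation). This gives the ring-A β-keto ester 9 and the α-benzyl enone 12.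
3. Keto ester 9 is cut at C1'–C6' (acylation of Meldrum's acid by acid 7). Ring A is cut at its two aryl–CH2 bonds (C2 and C6, Friedel–Crafts benzylation with 5) and at the side-chain C=C (Wittig reaction on aldehyde 1).
4. Enone 12 comes from raspberry ketone 10 by O-benzylation and α-methylenation.
5. Forward: ring A is bought and elaborated (steps 1–6), ring B is the only ring built (step 9) and is aromatised in step 11; all benzyl ethers fall in the last step.
6. Stereochemistry: the target has no stereogenic element; the sp3 centres that appear in 13–17 form as mixtures and are erased on aromatisation.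

Key step: step 9

Remark: the target is achiral, so no enantiomer has to be selected and compounds 13–17 are drawn without configuration (diastereomer mixtures). Abbreviations used in names: BOB = 4-(benzyloxy)benzyl; ArA = 3-(benzyloxy)-2,6-bis[4-(benzyloxy)benzyl]-5-methoxyphenyl (the fully protected ring A).

**Route**

Step 1
Reactants: 1 3-hydroxy-5-methoxybenzaldehyde
Product: 2 ethyl (E)-3-(3-hydroxy-5-methoxyphenyl)prop-2-enoate
Conditions: Ph3P=CHCO2Et (1.2 equiv), toluene, 80 °C
Reagents that add atoms: ethyl (triphenylphosphoranylidene)acetate, CCOC(=O)C=P(c1ccccc1)(c1ccccc1)c1ccccc1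
Why: Wittig olefination with a stabilised ylide tolerates the free phenol and should give the E-cinnamate, whose geometry is irrelevant after step 2.

Step 2
Reactants: 2 ethyl (E)-3-(3-hydroxy-5-methoxyphenyl)prop-2-enoate
Product: 3 ethyl 3-(3-hydroxy-5-methoxyphenyl)propanoate
Conditions: H2 (1 atm), 10% Pd/C, EtOAc, rt
Reagents that add atoms: none
Why: Catalytic hydrogenation saturates the conjugated C=C and leaves arene, ester and phenol untouched.

Step 3
Reactants: 3 ethyl 3-(3-hydroxy-5-methoxyphenyl)propanoate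
Product: 4 ethyl 3-[3-(benzyloxy)-5-methoxyphenyl]propanoate
Conditions: BnBr, K2CO3, DMF, rt
Reagents that add atoms: benzyl bromide, BrCc1ccccc1
Why: Williamson etherification of the phenoxide; carbonate does not deprotonate the ester α-CH2.

Step 4
Reactants: 4 ethyl 3-[3-(benzyloxy)-5-methoxyphenyl]propanoate; 5 4-(benzyloxy)benzyl alcohol (2.2 equiv)
Product: 6 ethyl 3-ArA-propanoate
Conditions: Sc(OTf)3 (10 mol%), MeNO2/CH2Cl2, 0 °C → rt, slow addition of 5
Reagents that add atoms: none
Why: Lewis-acid-catalysed Friedel–Crafts benzylation with a p-alkoxybenzyl alcohol should enter at C2 and C6, the two positions para to an ether oxygen, while C4 between the two alkoxy groups is the least reactive site, as in the 4,6-disubstitution of resorcinol diethers.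

Step 5
Reactants: 6 ethyl 3-ArA-propanoate
Product: 7 3-ArA-propanoic acid
Conditions: NaOH, THF/MeOH/H2O, 50 °C; then aq. HCl
Reagents that add atoms: sodium hydroxide, [Na+].[OH-]
Why: Saponification of the ethyl ester; aryl benzyl and methyl ethers are inert to hydroxide.

Step 6
Reactants: 7 3-ArA-propanoic acid
Product: 9 ethyl 5-ArA-3-oxopentanoate, via acyl Meldrum's acid 8 (not isolated)
Conditions: Meldrum's acid, DCC, DMAP, CH2Cl2, 0 °C → rt; filter; then EtOH, reflux
Reagents that add atoms: Meldrum's acid, CC1(C)OC(=O)CC(=O)O1; ethanol, CCO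
Why: Oikawa–Yonemitsu homologation, in which the DCC-activated acid C-acylates Meldrum's acid and ethanolysis of the adduct with loss of acetone and CO2 gives the β-keto ester under neutral conditions.

Step 7
Reactants: 10 4-(4-hydroxyphenyl)butan-2-one (raspberry ketone)
Product: 11 4-[4-(benzyloxy)phenyl]butan-2-one
Conditions: BnBr, K2CO3, acetone, reflux
Reagents that add atoms: benzyl bromide, BrCc1ccccc1
Why: Williamson etherification of the phenol; the ketone is not alkylated by carbonate.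

Step 8
Reactants: 11 4-[4-(benzyloxy)phenyl]butan-2-one
Product: 12 3-[4-(benzyloxy)benzyl]but-3-en-2-one
Conditions: (CH2O)n, N-methylanilinium trifluoroacetate, THF, reflux; used freshly
Reagents that add atoms: formaldehyde (as paraformaldehyde), C=O
Why: Mannich-type α-methylenation (Gras conditions), in which acid-catalysed enolisation toward the more substituted α-carbon, aminomethylation and β-elimination of the amine give the 1,1-disubstituted enone.

Step 9
Reactants: 9 ethyl 5-ArA-3-oxopentanoate; 12 3-[4-(benzyloxy)benzyl]but-3-en-2-one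
Product: 15 ethyl 5-BOB-4-oxo-2-(2-ArA-ethyl)cyclohex-2-ene-1-carboxylate (diastereomer mixture), via Michael adduct 13 (not isolated), via aldol ketol 14 (not isolated)
Conditions: DBU (10 mol%), THF, 0 °C → rt; then pyrrolidine/AcOH (30 mol% each), toluene, reflux, Dean–Stark
Reagents that add atoms: none
Why: Catalytic base generates the stabilised enolate of 9 at the carbon between its two carbonyl groups, which adds to the unsubstituted CH2 terminus of 12 and forms C5'–C6' (adduct 13). Pyrrolidinium acetate then converts the methyl ketone of 13 into its less substituted enamine, whose terminal carbon attacks the ketone of the keto ester to form C1'–C2' (ketol 14), and loss of water gives the conjugated enone 15. The closest known reaction is the Robinson annulation of acetoacetic esters with methyl vinyl ketone that delivers Hagemann's ester. Ring B closes in the 6-(enolendo)-exo-trig mode. The two new stereocentres (C1 and C5 of the cyclohexene) form without control and are both destroyed on aromatisation. The step needs the methyl carbon as nucleophile and the keto-ester ketone as electrophile: the ester fixes the site of conjugate addition, the competing aldol from the C4 methylene of the keto ester would need a more hindered enamine attacking an α-branched ketone, and the absence of stoichiometric alkoxide suppresses Claisen closure onto the ester.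

Step 10
Reactants: 15 ethyl 5-BOB-4-oxo-2-(2-ArA-ethyl)cyclohex-2-ene-1-carboxylate
Product: 17 6-BOB-3-(2-ArA-ethyl)cyclohex-2-en-1-one, via cyclohexenone acid 16 (not isolated)
Conditions: KOH, EtOH/THF/H2O, reflux; then aq. HCl to pH 2, 70 °C
Reagents that add atoms: none
Why: Saponification of the vinylogous β-keto ester and decarboxylation of the resulting vinylogous β-keto acid on acidification and warming, as in the conversion of Hagemann's ester into 3-methylcyclohex-2-enone.

Step 11
Reactants: 17 6-BOB-3-(2-ArA-ethyl)cyclohex-2-en-1-one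
Product: 18 2-BOB-5-(2-ArA-ethyl)phenol
Conditions: Pd(TFA)2 (5 mol%), 2-(dimethylamino)pyridine (10 mol%), TsOH·H2O (20 mol%), O2 (1 atm), DMSO, 80 °C
Reagents that add atoms: none
Why: Pd(II)-catalysed aerobic dehydrogenation of a cyclohexenone to a phenol (Pd enolate, β-hydride elimination, tautomerisation) can act only on the one ring that carries an enolisable carbonyl; aryl ethers and arenes are inert.

Step 12
Reactants: 18 2-BOB-5-(2-ArA-ethyl)phenol
Product: 19 5-{2-[3-hydroxy-2,6-bis(4-hydroxybenzyl)-5-methoxyphenyl]ethyl}-2-(4-hydroxybenzyl)phenol (CNP0207338.0)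
Conditions: H2 (1 atm), 10% Pd/C, THF/MeOH, rt
Reagents that add atoms: none
Why: Hydrogenolysis of the four aryl benzyl ethers over Pd/C; the diarylmethane C–C bonds and the methyl ether should survive at 1 atm and room temperature.

**Compound list**

1 | 3-hydroxy-5-methoxybenzaldehyde | COc1cc(O)cc(C=O)c1 | starting material
2 | ethyl (E)-3-(3-hydroxy-5-methoxyphenyl)prop-2-enoate | CCOC(=O)/C=C/c1cc(O)cc(OC)c1 | intermediate
3 | ethyl 3-(3-hydroxy-5-methoxyphenyl)propanoate | CCOC(=O)CCc1cc(O)cc(OC)c1 | intermediate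
4 | ethyl 3-[3-(benzyloxy)-5-methoxyphenyl]propanoate | CCOC(=O)CCc1cc(OCc2ccccc2)cc(OC)c1 | intermediate
5 | 4-(benzyloxy)benzyl alcohol | OCc1ccc(OCc2ccccc2)cc1 | starting material
6 | ethyl 3-{3-(benzyloxy)-2,6-bis[4-(benzyloxy)benzyl]-5-methoxyphenyl}propanoate | CCOC(=O)CCc1c(Cc2ccc(OCc3ccccc3)cc2)c(OCc2ccccc2)cc(OC)c1Cc1ccc(OCc2ccccc2)cc1 | intermediate
7 | 3-{3-(benzyloxy)-2,6-bis[4-(benzyloxy)benzyl]-5-methoxyphenyl}propanoic acid | OC(=O)CCc1c(Cc2ccc(OCc3ccccc3)cc2)c(OCc2ccccc2)cc(OC)c1Cc1ccc(OCc2ccccc2)cc1 | intermediate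
8 | 5-(3-ArA-propanoyl)-2,2-dimethyl-1,3-dioxane-4,6-dione (acyl Meldrum's acid) | CC1(C)OC(=O)C(C(=O)CCc2c(Cc3ccc(OCc4ccccc4)cc3)c(OCc3ccccc3)cc(OC)c2Cc2ccc(OCc3ccccc3)cc2)C(=O)O1 | intermediate
9 | ethyl 5-ArA-3-oxopentanoate | CCOC(=O)CC(=O)CCc1c(Cc2ccc(OCc3ccccc3)cc2)c(OCc2ccccc2)cc(OC)c1Cc1ccc(OCc2ccccc2)cc1 | intermediate
10 | 4-(4-hydroxyphenyl)butan-2-one (raspberry ketone) | CC(=O)CCc1ccc(O)cc1 | starting material
11 | 4-[4-(benzyloxy)phenyl]butan-2-one | CC(=O)CCc1ccc(OCc2ccccc2)cc1 | intermediate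
12 | 3-[4-(benzyloxy)benzyl]but-3-en-2-one | CC(=O)C(=C)Cc1ccc(OCc2ccccc2)cc1 | intermediate
13 | ethyl 2-(3-ArA-propanoyl)-4-BOB-5-oxohexanoate (Michael adduct, diastereomer mixture) | CCOC(=O)C(CC(Cc1ccc(OCc2ccccc2)cc1)C(C)=O)C(=O)CCc1c(Cc2ccc(OCc3ccccc3)cc2)c(OCc2ccccc2)cc(OC)c1Cc1ccc(OCc2ccccc2)cc1 | intermediate
14 | ethyl 5-BOB-2-hydroxy-4-oxo-2-(2-ArA-ethyl)cyclohexane-1-carboxylate (ketol, diastereomer mixture) | CCOC(=O)C1CC(Cc2ccc(OCc3ccccc3)cc2)C(=O)CC1(O)CCc1c(Cc2ccc(OCc3ccccc3)cc2)c(OCc2ccccc2)cc(OC)c1Cc1ccc(OCc2ccccc2)cc1 | intermediate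
15 | ethyl 5-BOB-4-oxo-2-(2-ArA-ethyl)cyclohex-2-ene-1-carboxylate (diastereomer mixture) | CCOC(=O)C1CC(Cc2ccc(OCc3ccccc3)cc2)C(=O)C=C1CCc1c(Cc2ccc(OCc3ccccc3)cc2)c(OCc2ccccc2)cc(OC)c1Cc1ccc(OCc2ccccc2)cc1 | intermediate
16 | 5-BOB-4-oxo-2-(2-ArA-ethyl)cyclohex-2-ene-1-carboxylic acid | OC(=O)C1CC(Cc2ccc(OCc3ccccc3)cc2)C(=O)C=C1CCc1c(Cc2ccc(OCc3ccccc3)cc2)c(OCc2ccccc2)cc(OC)c1Cc1ccc(OCc2ccccc2)cc1 | intermediate
17 | 6-BOB-3-(2-ArA-ethyl)cyclohex-2-en-1-one (racemic) | O=C1C=C(CCc2c(Cc3ccc(OCc4ccccc4)cc3)c(OCc3ccccc3)cc(OC)c2Cc2ccc(OCc3ccccc3)cc2)CCC1Cc1ccc(OCc2ccccc2)cc1 | intermediate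
18 | 2-BOB-5-(2-ArA-ethyl)phenol | Oc1cc(CCc2c(Cc3ccc(OCc4ccccc4)cc3)c(OCc3ccccc3)cc(OC)c2Cc2ccc(OCc3ccccc3)cc2)ccc1Cc1ccc(OCc2ccccc2)cc1 | intermediate
19 | 5-{2-[3-hydroxy-2,6-bis(4-hydroxybenzyl)-5-methoxyphenyl]ethyl}-2-(4-hydroxybenzyl)phenol (CNP0207338.0) | COc1cc(O)c(Cc2ccc(O)cc2)c(CCc2ccc(Cc3ccc(O)cc3)c(O)c2)c1Cc1ccc(O)cc1 | target

**Step count and risks**

Total step count: 12. Longest linear sequence: 10 steps (1–6, then 9–12); steps 7–8 form the short convergent arm.

Steps most likely to fail: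

Step 4 (double Friedel–Crafts benzylation). The benzyl cation may also attack C4 or add a third time, and the benzyl alcohol may oligomerise, so that site control and the degree of alkylation are lost. The fallback sets out from 4 and comes back at 6. Bromination of 4 with N-bromosuccinimide (2.1 equiv, MeCN, 0 °C → rt) should give ethyl 3-[3-(benzyloxy)-2,6-dibromo-5-methoxyphenyl]propanoate F1, the halogens entering para to the ether oxygens as in the dibromination of 3,5-dialkoxyalkylbenzenes. Twofold Negishi coupling of F1 with [4-(benzyloxy)benzyl]zinc chloride F2 (from commercial 4-(benzyloxy)benzyl chloride, Zn dust and LiCl in THF) under Pd(OAc)2/SPhos in THF at 60 °C then places both benzyl groups on the halogen-bearing carbons and gives 6.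

Step 9 (annulation). Conjugate addition to the α-branched enone may be slow next to self-condensation of the enone or a second addition, and the ring may close in another sense. The fallback sets out from 9 and comes back at 17; it moves the benzyl group to a later enolate alkylation. The same two-stage protocol with but-3-en-2-one, the parent case of this annulation, should pass through ethyl 2-(3-ArA-propanoyl)-5-oxohexanoate F3 and ethyl 2-hydroxy-4-oxo-2-(2-ArA-ethyl)cyclohexane-1-carboxylate F4 to ethyl 4-oxo-2-(2-ArA-ethyl)cyclohex-2-ene-1-carboxylate F5. Saponification and decarboxylation as in step 10, through 4-oxo-2-(2-ArA-ethyl)cyclohex-2-ene-1-carboxylic acid F6, should give 3-(2-ArA-ethyl)cyclohex-2-en-1-one F7. Its kinetic cross-conjugated lithium enolate (LDA, THF, −78 °C) is alkylated at C6 with commercial 4-(benzyloxy)benzyl bromide to give 17.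

Step 11 (aerobic dehydrogenation). Turnover may stop early through catalyst deactivation, or oxidation may spread to the doubly benzylic CH2 groups. The fallback sets out from 17 and comes back at 18. Kinetic deprotonation at C6 (LDA, THF, −78 °C) and trapping with PhSeCl should give 6-BOB-6-(phenylselanyl)-3-(2-ArA-ethyl)cyclohex-2-en-1-one F8. Oxidation with H2O2 (pyridine, CH2Cl2, 0 °C → rt) gives the selenoxide 6-BOB-6-(phenylseleninyl)-3-(2-ArA-ethyl)cyclohex-2-en-1-one F9, whose syn-elimination leads to 2-BOB-5-(2-ArA-ethyl)cyclohexa-2,5-dien-1-one F10, the keto tautomer of 18, which should aromatise spontaneously.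

**Further compounds**

F1 | step 4 | ethyl 3-[3-(benzyloxy)-2,6-dibromo-5-methoxyphenyl]propanoate | CCOC(=O)CCc1c(Br)c(OCc2ccccc2)cc(OC)c1Br
F2 | step 4 | [4-(benzyloxy)benzyl]zinc chloride | Cl[Zn]Cc1ccc(OCc2ccccc2)cc1
F3 | step 9 | ethyl 2-(3-ArA-propanoyl)-5-oxohexanoate | CCOC(=O)C(CCC(C)=O)C(=O)CCc1c(Cc2ccc(OCc3ccccc3)cc2)c(OCc2ccccc2)cc(OC)c1Cc1ccc(OCc2ccccc2)cc1
F4 | step 9 | ethyl 2-hydroxy-4-oxo-2-(2-ArA-ethyl)cyclohexane-1-carboxylate | CCOC(=O)C1CCC(=O)CC1(O)CCc1c(Cc2ccc(OCc3ccccc3)cc2)c(OCc2ccccc2)cc(OC)c1Cc1ccc(OCc2ccccc2)cc1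
F5 | step 9 | ethyl 4-oxo-2-(2-ArA-ethyl)cyclohex-2-ene-1-carboxylate | CCOC(=O)C1CCC(=O)C=C1CCc1c(Cc2ccc(OCc3ccccc3)cc2)c(OCc2ccccc2)cc(OC)c1Cc1ccc(OCc2ccccc2)cc1
F6 | step 9 | 4-oxo-2-(2-ArA-ethyl)cyclohex-2-ene-1-carboxylic acid | OC(=O)C1CCC(=O)C=C1CCc1c(Cc2ccc(OCc3ccccc3)cc2)c(OCc2ccccc2)cc(OC)c1Cc1ccc(OCc2ccccc2)cc1
F7 | step 9 | 3-(2-ArA-ethyl)cyclohex-2-en-1-one | O=C1C=C(CCc2c(Cc3ccc(OCc4ccccc4)cc3)c(OCc3ccccc3)cc(OC)c2Cc2ccc(OCc3ccccc3)cc2)CCC1
F8 | step 11 | 6-BOB-6-(phenylselanyl)-3-(2-ArA-ethyl)cyclohex-2-en-1-one | O=C1C=C(CCc2c(Cc3ccc(OCc4ccccc4)cc3)c(OCc3ccccc3)cc(OC)c2Cc2ccc(OCc3ccccc3)cc2)CCC1(Cc1ccc(OCc2ccccc2)cc1)[Se]c1ccccc1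
F9 | step 11 | 6-BOB-6-(phenylseleninyl)-3-(2-ArA-ethyl)cyclohex-2-en-1-one | O=C1C=C(CCc2c(Cc3ccc(OCc4ccccc4)cc3)c(OCc3ccccc3)cc(OC)c2Cc2ccc(OCc3ccccc3)cc2)CCC1(Cc1ccc(OCc2ccccc2)cc1)[Se](=O)c1ccccc1
F10 | step 11 | 2-BOB-5-(2-ArA-ethyl)cyclohexa-2,5-dien-1-one | O=C1C=C(CCc2c(Cc3ccc(OCc4ccccc4)cc3)c(OCc3ccccc3)cc(OC)c2Cc2ccc(OCc3ccccc3)cc2)CC=C1Cc1ccc(OCc2ccccc2)cc1
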